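A direct plan would acylate resorcinol A1 with 3-hydroxy-4-methoxyphenylacetic acid A2 to the deoxybenzoin A3, would add C-2 with a formamide acetal to close ring C and give calycosin A4, and would prenylate O-7 last.
Its weakest steps would be the Friedel–Crafts C-acylation, because three free phenols and a free acid in hot Lewis acid would invite esters, double acylation and a hard isolation;
the final O-prenylation, because it would have to tell the 7-OH from the 3'-OH by acidity alone, with C-alkylation and bis-ethers as side paths;
and the one-carbon insertion, because it would spend a whole step on a single carbon atom.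

The route would rest on a biosynthesis-like skeletal shift of a chalcone. Ring A would enter as a 2-fluoroaryl ketone whose only phenol is prenylated first, ring B as unprotected isovanillin. In the key step a Lewis acid would open the chalcone epoxide at the benzylic carbon on ring B (cation stabilised by the para 4'-methoxy group), and the aroyl group would migrate there (formal 2,3-aryl shift), giving the C3–C4 bond and the C-2 aldehyde; its enolate oxygen would then displace the fluorine on C-8a, activated by the ortho C-4 carbonyl, and close ring C (O1–C8a). Friedel–Crafts acylation, one-carbon insertion and the choice between two phenols would all disappear, without protecting groups.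

Key step: step 4

Assumption: ketone 1 is taken as a commercial building block; epoxide 6 would be racemic and trans (one enantiomer is drawn), its two stereocentres would vanish in step 4, and the target is achiral.

Step 1
Reactants: 1 1-(2-fluoro-4-hydroxyphenyl)ethan-1-one; 2 prenyl bromide (1-bromo-3-methylbut-2-ene)
Product: 3 1-[2-fluoro-4-(3-methylbut-2-en-1-yloxy)phenyl]ethan-1-one
Conditions: K2CO3 (1.5 equiv), acetone, 50 °C, 6 h
Reagents that add atoms: none
Why: Williamson ether synthesis (SN2 at the primary allylic bromide) on the only phenol of 1, whose para-acyl phenoxide should alkylate cleanly on oxygen; no stereocentre is formed.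

Step 2
Reactants: 3 1-[2-fluoro-4-(3-methylbut-2-en-1-yloxy)phenyl]ethan-1-one; 4 isovanillin (3-hydroxy-4-methoxybenzaldehyde)
Product: 5 (E)-1-[2-fluoro-4-(3-methylbut-2-en-1-yloxy)phenyl]-3-(3-hydroxy-4-methoxyphenyl)prop-2-en-1-one
Conditions: KOH (3 equiv, 50% aq), EtOH, 0 °C → rt, 24 h; AcOH to pH 6
Reagents that add atoms: none
Why: Claisen–Schmidt condensation in which the enolate of methyl ketone 3 adds to the non-enolisable aldehyde 4 and E1cB loss of water gives the conjugated E-enone; the phenoxide of 4 sits meta to the formyl group and should lower its reactivity only mildly, and the fluorine, activated only by an ortho ketone that the para prenyloxy group makes less electron-poor, should survive hydroxide at room temperature.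

Step 3
Reactants: 5 (E)-1-[2-fluoro-4-(3-methylbut-2-en-1-yloxy)phenyl]-3-(3-hydroxy-4-methoxyphenyl)prop-2-en-1-one
Product: 6 rac-[2-fluoro-4-(3-methylbut-2-en-1-yloxy)phenyl][(2R,3S)-3-(3-hydroxy-4-methoxyphenyl)oxiran-2-yl]methanone (trans epoxy ketone)
Conditions: 30% aq H2O2 (4 equiv), NaOH (2.2 equiv), MeOH–THF 2:1, 0 °C → rt; NaH2PO4 buffer to pH 7; used crude
Reagents that add atoms: hydrogen peroxide (OO)
Why: Weitz–Scheffer nucleophilic epoxidation in which hydroperoxide anion adds to the enone β-carbon and the enolate closes the oxirane with loss of hydroxide, so the electron-rich prenyl alkene should stay untouched; bond rotation in the enolate intermediate should give the more stable trans epoxide as a racemate.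

Step 4
Reactants: 6 rac-[2-fluoro-4-(3-methylbut-2-en-1-yloxy)phenyl][(2R,3S)-3-(3-hydroxy-4-methoxyphenyl)oxiran-2-yl]methanone
Product: 8 7-prenyloxy-3'-hydroxy-4'-methoxyisoflavone (target), via ketoaldehyde 7 (not isolated)
Conditions: BF3·OEt2 (0.3 equiv), CH2Cl2 (0.02 M), −40 → −10 °C, 30 min; then K2CO3 (3 equiv), DMF, CH2Cl2 distilled off, 70 °C, 3 h
Reagents that add atoms: none
Why: Meinwald-type rearrangement of an α,β-epoxy ketone followed by intramolecular SNAr: BF3 should open the oxirane at the benzylic carbon, where the cation is stabilised by the para methoxy group of ring B, and the neighbouring aroyl group should migrate to that carbon (1,2-acyl shift), which forms the C3–C4 bond, places ring B on C-3 and leaves the former epoxide oxygen on C-2 as the aldehyde of 7. The closest known reactions are the BF3 rearrangement of chalcone epoxides to α-formyl deoxybenzoins and the carbonate-mediated closure of 2-fluoroaryl 1,3-dicarbonyl compounds to chromones. Ring C closes by attack of the Z-enolate oxygen of 7 on C-8a (six-membered ring, addition–elimination through a Meisenheimer complex stabilised by the ortho C-4 carbonyl) with loss of fluoride. No stereocentre is formed and both epoxide stereocentres are erased, so the racemic nature of 6 is of no consequence. The step needs acyl and not hydride migration, which the known preference of aroyl groups in chalcone epoxides should secure, and it needs the prenyl ether to survive, for which the very easy ionisation of this epoxide allows a substoichiometric Lewis acid at low temperature. Intramolecular O-arylation should outrun attack of the ring B phenoxide on another molecule because it is a six-membered closure.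

**Compound list**
1 | 1-(2-fluoro-4-hydroxyphenyl)ethan-1-one | CC(=O)c1ccc(O)cc1F | starting material
2 | prenyl bromide (1-bromo-3-methylbut-2-ene) | CC(C)=CCBr | starting material
3 | 1-[2-fluoro-4-(3-methylbut-2-en-1-yloxy)phenyl]ethan-1-one | CC(=O)c1ccc(OCC=C(C)C)cc1F | intermediate
4 | isovanillin (3-hydroxy-4-methoxybenzaldehyde) | COc1ccc(C=O)cc1O | starting material
5 | (E)-1-[2-fluoro-4-(3-methylbut-2-en-1-yloxy)phenyl]-3-(3-hydroxy-4-methoxyphenyl)prop-2-en-1-one | COc1ccc(/C=C/C(=O)c2ccc(OCC=C(C)C)cc2F)cc1O | intermediate
6 | rac-[2-fluoro-4-(3-methylbut-2-en-1-yloxy)phenyl][(2R,3S)-3-(3-hydroxy-4-methoxyphenyl)oxiran-2-yl]methanone (trans; one enantiomer drawn) | O=C(c1ccc(OCC=C(C)C)cc1F)[C@@H]1O[C@H]1c2ccc(OC)c(O)c2 | intermediate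
7 | 3-[2-fluoro-4-(3-methylbut-2-en-1-yloxy)phenyl]-2-(3-hydroxy-4-methoxyphenyl)-3-oxopropanal (racemic, largely enolised) | COc1ccc(C(C=O)C(=O)c2ccc(OCC=C(C)C)cc2F)cc1O | intermediate
8 | 7-prenyloxy-3'-hydroxy-4'-methoxyisoflavone (3-(3-hydroxy-4-methoxyphenyl)-7-(3-methylbut-2-en-1-yloxy)-4H-chromen-4-one; achiral) | COc1ccc(-c2coc3cc(OCC=C(C)C)ccc3c2=O)cc1O | target

Total step count: 4. Longest linear sequence: 4.

**Steps most likely to fail**

First, step 4. The Lewis acid might ionise or shift the acid-labile prenyl ether. Hydride might migrate in place of the aroyl group. The product might be held back as a boron chelate, or lose its formyl group by retro-Claisen cleavage in the basic second stage. The fallback would avoid the epoxide and the Lewis acid altogether and would set out from ketone 3. A palladium-catalysed α-arylation of 3 with commercially available (5-bromo-2-methoxyphenoxy)(tert-butyl)dimethylsilane (Pd(OAc)2, XPhos, K3PO4, toluene, 90 °C) would give 2-[3-(tert-butyldimethylsilyloxy)-4-methoxyphenyl]-1-[2-fluoro-4-(3-methylbut-2-en-1-yloxy)phenyl]ethan-1-one F1. The trisubstituted prenyl ether should be slow to ionise at zerovalent palladium under the bulky ligand. Claisen formylation (ethyl formate, NaH, THF, 0 °C → rt) would give 2-[3-(tert-butyldimethylsilyloxy)-4-methoxyphenyl]-3-[2-fluoro-4-(3-methylbut-2-en-1-yloxy)phenyl]-3-oxopropanal F2. Heating F2 with K2CO3 in DMF at 70 °C would close ring C by the same SNAr to 3-[3-(tert-butyldimethylsilyloxy)-4-methoxyphenyl]-7-(3-methylbut-2-en-1-yloxy)-4H-chromen-4-one F3. The fluoride set free should take off the aryl silyl group in the same flask, so that the sequence comes back to the route at target 8.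

Second, step 3. Hydroperoxide addition might be slow, because the β-aryl group of the enone is an electron-rich phenoxide under the conditions. Retro-aldol cleavage or displacement of the fluorine by hydroperoxide might compete, and the para-alkoxybenzylic epoxide might open on isolation. The fallback would build the oxirane by a Darzens condensation and would set out from ketone 3 and aldehyde 4. Chlorination of 3 through its lithium enolate (LiN(SiMe3)2, THF, −78 °C; N-chlorosuccinimide) would give 2-chloro-1-[2-fluoro-4-(3-methylbut-2-en-1-yloxy)phenyl]ethan-1-one F4. Silylation of 4 (tert-butyldimethylsilyl chloride, imidazole, DMF) would give 3-(tert-butyldimethylsilyloxy)-4-methoxybenzaldehyde F5. Condensation of F4 with F5 (LiN(SiMe3)2, THF, −78 → 0 °C) would give rac-[(2R,3S)-3-[3-(tert-butyldimethylsilyloxy)-4-methoxyphenyl]oxiran-2-yl][2-fluoro-4-(3-methylbut-2-en-1-yloxy)phenyl]methanone F6. Desilylation (Bu4NF buffered with AcOH, THF, 0 °C) would come back to the route at epoxide 6.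

Third, step 2. The condensation might stall because the aldehyde is deactivated as its phenoxide; aldehyde 4 might disproportionate (Cannizzaro); and hydroxide or ethoxide might slowly displace the ketone-activated fluorine. The fallback would make the enone by a Heck reaction and would set out from ketone 3. One-pot α-methylenation (paraformaldehyde, diisopropylammonium trifluoroacetate, THF, reflux) would give 1-[2-fluoro-4-(3-methylbut-2-en-1-yloxy)phenyl]prop-2-en-1-one F7. Coupling of F7 with 5-iodo-2-methoxyphenol (Pd(OAc)2, NaHCO3, Bu4NCl, DMF, 60 °C) would come back to the route at chalcone 5.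

**Further compounds**
F1 | step 4 | 2-[3-(tert-butyldimethylsilyloxy)-4-methoxyphenyl]-1-[2-fluoro-4-(3-methylbut-2-en-1-yloxy)phenyl]ethan-1-one | COc1ccc(CC(=O)c2ccc(OCC=C(C)C)cc2F)cc1O[Si](C)(C)C(C)(C)C
F2 | step 4 | 2-[3-(tert-butyldimethylsilyloxy)-4-methoxyphenyl]-3-[2-fluoro-4-(3-methylbut-2-en-1-yloxy)phenyl]-3-oxopropanal (racemic, enolised) | COc1ccc(C(C=O)C(=O)c2ccc(OCC=C(C)C)cc2F)cc1O[Si](C)(C)C(C)(C)C
F3 | step 4 | 3-[3-(tert-butyldimethylsilyloxy)-4-methoxyphenyl]-7-(3-methylbut-2-en-1-yloxy)-4H-chromen-4-one | COc1ccc(-c2coc3cc(OCC=C(C)C)ccc3c2=O)cc1O[Si](C)(C)C(C)(C)C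
F4 | step 3 | 2-chloro-1-[2-fluoro-4-(3-methylbut-2-en-1-yloxy)phenyl]ethan-1-one | O=C(CCl)c1ccc(OCC=C(C)C)cc1F
F5 | step 3 | 3-(tert-butyldimethylsilyloxy)-4-methoxybenzaldehyde | COc1ccc(C=O)cc1O[Si](C)(C)C(C)(C)C
F6 | step 3 | rac-[(2R,3S)-3-[3-(tert-butyldimethylsilyloxy)-4-methoxyphenyl]oxiran-2-yl][2-fluoro-4-(3-methylbut-2-en-1-yloxy)phenyl]methanone (trans; one enantiomer drawn) | O=C(c1ccc(OCC=C(C)C)cc1F)[C@@H]1O[C@H]1c2ccc(OC)c(O[Si](C)(C)C(C)(C)C)c2
F7 | step 2 | 1-[2-fluoro-4-(3-methylbut-2-en-1-yloxy)phenyl]prop-2-en-1-one | C=CC(=O)c1ccc(OCC=C(C)C)cc1F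
A1 | direct plan | resorcinol (benzene-1,3-diol) | Oc1cccc(O)c1
A2 | direct plan | 3-hydroxy-4-methoxyphenylacetic acid | COc1ccc(CC(=O)O)cc1O
A3 | direct plan | 1-(2,4-dihydroxyphenyl)-2-(3-hydroxy-4-methoxyphenyl)ethan-1-one | COc1ccc(CC(=O)c2ccc(O)cc2O)cc1O
A4 | direct plan | calycosin (7-hydroxy-3-(3-hydroxy-4-methoxyphenyl)-4H-chromen-4-one) | COc1ccc(-c2coc3cc(O)ccc3c2=O)cc1O
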